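**Retrosynthetic overview**

1. Target 19 ⇐ singlet-oxygen ene reaction on the only remaining olefin (C7=C8) of hydroxy-lactone 18 (last step).
2. δ-Lactone ⇐ 6-exo opening of the 3,4-oxirane by the C17 carboxylate; the C15–C17 arm and the C1/C15 stereocentres ⇐ Ireland–Claisen rearrangement of a macrocyclic (13S)-allylic propionate, then saturation of C13=C14.
3. 14-Membered carbocycle ⇐ ligand-controlled intramolecular alkenylzinc-to-aldehyde addition (C13–C14 bond) of ynal 8; C1 and C14 come from acetylide.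
4. Both oxiranes (C3, C4, C11, C12) ⇐ one-pot double Sharpless epoxidation of 12-hydroxyfarnesol, made from farnesyl acetate by SeO2 oxidation.
5. Ring order: two oxiranes in one operation → carbocycle → δ-lactone (formed at the cost of the 3,4-oxirane).

Assumption: (2E,6E)-farnesyl acetate is bought isomerically pure; ring locants C1–C14 follow cembrane numbering (C15/C16/C17 = propionate carbons on C1; C18, C19, C20 = methyls on C4, C8, C12), which makes the target (1R,3R,4S,7S,11S,12S,15S).

**Route**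

Step 1
Reactants: 1 (2E,6E)-farnesyl acetate
Product: 2 (2E,6E,10E)-12-hydroxy-3,7,11-trimethyldodeca-2,6,10-trien-1-yl acetate
Conditions: SeO2 (0.1 equiv), salicylic acid (0.1 equiv), t-BuOOH (3 equiv), CH2Cl2, 0 °C → rt
Reagents that add atoms: tert-butyl hydroperoxide, CC(C)(C)OO
Why: Catalytic SeO2 allylic oxidation (ene reaction then [2,3]-shift) attacks the (E)-methyl of the terminal olefin, the 2,3-olefin being deactivated by its allylic acetate, so only the 10E geometry is fixed and no stereocentre is made.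

Step 2
Reactants: 2 (2E,6E,10E)-12-hydroxy-3,7,11-trimethyldodeca-2,6,10-trien-1-yl acetate
Product: 3 (2E,6E,10E)-3,7,11-trimethyldodeca-2,6,10-triene-1,12-diol
Conditions: K2CO3 (cat.), MeOH, rt
Reagents that add atoms: none
Why: Base-catalysed transesterification frees the second allylic alcohol so that both chain ends can direct an epoxidation.

Step 3
Reactants: 3 (2E,6E,10E)-3,7,11-trimethyldodeca-2,6,10-triene-1,12-diol
Product: 4 (2S,3S,6E,10S,11S)-2,3:10,11-diepoxy-3,7,11-trimethyldodec-6-ene-1,12-diol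
Conditions: Ti(OiPr)4 (0.2 equiv), L-(+)-diethyl tartrate (0.28 equiv), t-BuOOH (4 equiv, anhydrous), 4 Å MS, CH2Cl2, −25 °C
Reagents that add atoms: tert-butyl hydroperoxide, CC(C)(C)OO
Why: Double Katsuki–Sharpless asymmetric epoxidation: each allylic alcohol delivers oxygen to its own (E)-olefin from the face set by L-(+)-tartrate, giving an (S,S)-oxirane at both ends (four stereocentres, two rings in one operation) while the isolated central olefin is inert, and the minor facial error at either end is removed as a diastereomer.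

Step 4
Reactants: 4 (2S,3S,6E,10S,11S)-2,3:10,11-diepoxy-3,7,11-trimethyldodec-6-ene-1,12-diol
Product: 5 (2S,3S,6E,10S,11R)-2,3:10,11-diepoxy-12-iodo-2,6,10-trimethyldodec-6-en-1-ol
Conditions: I2 (1.05 equiv), PPh3 (1.05 equiv), imidazole (2.2 equiv), CH2Cl2, −20 → 0 °C
Reagents that add atoms: iodine, II
Why: Garegg–Samuelsson (Appel-type) iodination ends in an SN2 displacement that is fast at the CH2 next to the CH-oxirane carbon and slow at the neopentyl-type CH2 next to the fully substituted oxirane carbon, so the mono-iodide at the future C2 forms selectively without touching a stereocentre (the 11R label only reflects the new priority of CH2I).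

Step 5
Reactants: 5 (2S,3S,6E,10S,11R)-2,3:10,11-diepoxy-12-iodo-2,6,10-trimethyldodec-6-en-1-ol; 6 lithium acetylide–ethylenediamine complex (3 equiv)
Product: 7 (2S,3S,6E,10S,11S)-2,3:10,11-diepoxy-2,6,10-trimethyltetradec-6-en-13-yn-1-ol
Conditions: DMSO/THF, 5 °C → rt
Reagents that add atoms: none
Why: SN2 alkylation of acetylide by the primary iodide brings in C1 and C14, and the trisubstituted oxiranes are not opened by acetylide without a Lewis acid, so all four stereocentres are retained.

Step 6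
Reactants: 7 (2S,3S,6E,10S,11S)-2,3:10,11-diepoxy-2,6,10-trimethyltetradec-6-en-13-yn-1-ol
Product: 8 (2R,3S,6E,10S,11S)-2,3:10,11-diepoxy-2,6,10-trimethyltetradec-6-en-13-ynal
Conditions: Dess–Martin periodinane, pyridine, CH2Cl2, 0 °C → rt
Reagents that add atoms: none
Why: Dess–Martin oxidation of the remaining primary alcohol gives an epoxy aldehyde with no α-hydrogen, which therefore cannot epimerise (2R is only a priority change).

Step 7
Reactants: 8 (2R,3S,6E,10S,11S)-2,3:10,11-diepoxy-2,6,10-trimethyltetradec-6-en-13-ynal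
Product: 11 (1(14)E,3S,4S,7E,11S,12S,13S)-3,4:11,12-diepoxy-4,8,12-trimethylcyclotetradeca-1(14),7-dien-13-ol, via alkenyldicyclohexylborane 9 (not isolated), via alkenylethylzinc 10 (not isolated)
Conditions: (c-C6H11)2BH (1.05 equiv), toluene, 0 °C; then slow addition to Et2Zn (1.5 equiv), (−)-DAIB (5 mol %), toluene, 0 °C, 0.005 M; H2O
Reagents that add atoms: none
Why: Oppolzer-type asymmetric macrocyclisation: the borane hydroborates only the terminal alkyne, boron-to-zinc exchange gives the (E)-alkenylzinc, and the amino-alcohol ligand directs intramolecular alkenyl transfer to the Si face of the hindered aldehyde, closing the 14-membered ring and setting C13 as S under ligand control.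

Step 8
Reactants: 11 (1(14)E,3S,4S,7E,11S,12S,13S)-3,4:11,12-diepoxy-4,8,12-trimethylcyclotetradeca-1(14),7-dien-13-ol; 12 propionic anhydride
Product: 13 propanoate ester of 11 at O13 (all stereocentres unchanged)
Conditions: Et3N, DMAP (cat.), CH2Cl2, rt
Reagents that add atoms: none
Why: DMAP-catalysed acylation of the only hydroxyl installs the three carbons C15–C17 as an allylic propionate.

Step 9
Reactants: 13 propanoate ester of 11
Product: 15 tert-butyldimethylsilyl (2S)-2-[(1S,3S,4S,7E,11S,12S,13E)-3,4:11,12-diepoxy-4,8,12-trimethylcyclotetradeca-7,13-dien-1-yl]propanoate, via silyl ketene acetal 14 (not isolated)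
Conditions: LiN(iPr)2, THF, −78 °C; t-BuMe2SiCl, HMPA, −78 → 40 °C
Reagents that add atoms: tert-butyldimethylsilyl chloride, CC(C)(C)[Si](C)(C)Cl
Why: Ireland–Claisen rearrangement: the kinetic (E)-enolate is silylated and rearranges through a chair transition state with C12 pseudo-equatorial, forming C1–C15 on the face from which O13 leaves, so that (13S) is relayed into the target configuration at C1 and the anti methyl at C15 (15S) while the olefin moves to C13=C14 (E).

Step 10
Reactants: 15 tert-butyldimethylsilyl (2S)-2-[(1S,3S,4S,7E,11S,12S,13E)-3,4:11,12-diepoxy-4,8,12-trimethylcyclotetradeca-7,13-dien-1-yl]propanoate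
Product: 16 tert-butyldimethylsilyl (2S)-2-[(1R,3S,4S,7E,11S,12S)-3,4:11,12-diepoxy-4,8,12-trimethylcyclotetradec-7-en-1-yl]propanoate
Conditions: 2-nitrobenzenesulfonylhydrazide, Et3N, CH2Cl2, rt, monitored
Reagents that add atoms: none
Why: Diimide reduction transfers H2 to the 1,2-disubstituted C13=C14 olefin in preference to the trisubstituted C7=C8 olefin and leaves oxiranes and the silyl ester alone, although the hindered position of C13=C14 narrows this preference (no stereocentre changes; C1 becomes R only by priority).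

Step 11
Reactants: 16 tert-butyldimethylsilyl (2S)-2-[(1R,3S,4S,7E,11S,12S)-3,4:11,12-diepoxy-4,8,12-trimethylcyclotetradec-7-en-1-yl]propanoate
Product: 18 (1R,3R,4S,7E,11S,12S,15S)-11,12-epoxy-4-hydroxycembr-7-en-17,3-olide, via tetrabutylammonium carboxylate 17 (not isolated)
Conditions: Bu4NF, THF, 0 → 45 °C; H2O
Reagents that add atoms: none
Why: Fluoride desilylation frees a naked carboxylate that opens the 3,4-oxirane by 6-exo-tet SN2 attack at C3 with inversion (3S → 3R), leaving O4 as the tertiary alcohol (4S), whereas the 11,12-oxirane could only be reached at its quaternary carbon through a seven-membered transition state and survives.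

Step 12
Reactants: 18 (1R,3R,4S,7E,11S,12S,15S)-11,12-epoxy-4-hydroxycembr-7-en-17,3-olide
Product: 19 (1R,3R,4S,7S,11S,12S,15S)-11,12-epoxy-7-hydroperoxy-4-hydroxycembr-8(19)-en-17,3-olide (CNP0319766.2)
Conditions: O2, hν (visible), tetraphenylporphyrin (cat.), CH2Cl2, −20 °C
Reagents that add atoms: oxygen, O=O
Why: Schenck ene reaction of singlet oxygen with the only olefin left: hydrogen abstraction from C19 on the more crowded side of the (E)-olefin gives the 7-hydroperoxide with the 8(19)-methylene, and C7 (S) is set by substrate control through attack on the exposed peripheral face of the macrocycle, with the 8-hydroperoxy-6-ene regioisomer and the C7 epimer removed by HPLC.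

**Compound list**

1 | (2E,6E)-farnesyl acetate | CC(C)=CCC/C(C)=C/CC/C(C)=C/COC(C)=O | starting material
2 | (2E,6E,10E)-12-hydroxy-3,7,11-trimethyldodeca-2,6,10-trien-1-yl acetate | OC/C(C)=C/CC/C(C)=C/CC/C(C)=C/COC(C)=O | intermediate
3 | (2E,6E,10E)-3,7,11-trimethyldodeca-2,6,10-triene-1,12-diol | OC/C(C)=C/CC/C(C)=C/CC/C(C)=C/CO | intermediate
4 | (2S,3S,6E,10S,11S)-2,3:10,11-diepoxy-3,7,11-trimethyldodec-6-ene-1,12-diol (chain C1 becomes ring C2, chain C12 becomes ring C13) | OC[C@@H]1O[C@@]1(C)CC/C=C(\C)CC[C@@H]1O[C@@]1(C)CO | intermediate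
5 | (2S,3S,6E,10S,11R)-2,3:10,11-diepoxy-12-iodo-2,6,10-trimethyldodec-6-en-1-ol | IC[C@@H]1O[C@@]1(C)CC/C=C(\C)CC[C@@H]1O[C@@]1(C)CO | intermediate
6 | lithium acetylide–ethylenediamine complex | [Li+].[C-]#C.NCCN | starting material
7 | (2S,3S,6E,10S,11S)-2,3:10,11-diepoxy-2,6,10-trimethyltetradec-6-en-13-yn-1-ol | C#CC[C@@H]1O[C@@]1(C)CC/C=C(\C)CC[C@@H]1O[C@@]1(C)CO | intermediate
8 | (2R,3S,6E,10S,11S)-2,3:10,11-diepoxy-2,6,10-trimethyltetradec-6-en-13-ynal | C#CC[C@@H]1O[C@@]1(C)CC/C=C(\C)CC[C@@H]1O[C@@]1(C)C=O | intermediate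
9 | (2R,3S,6E,10S,11S,13E)-14-(dicyclohexylboranyl)-2,3:10,11-diepoxy-2,6,10-trimethyltetradeca-6,13-dienal | C1CCCCC1B(C1CCCCC1)/C=C/C[C@@H]2O[C@@]2(C)CC/C=C(\C)CC[C@@H]2O[C@@]2(C)C=O | intermediate (not isolated)
10 | ethyl[(1E)-alkenyl]zinc analogue of 9 (ZnEt in place of the boryl group) | CC[Zn]/C=C/C[C@@H]1O[C@@]1(C)CC/C=C(\C)CC[C@@H]1O[C@@]1(C)C=O | intermediate (not isolated)
11 | (1(14)E,3S,4S,7E,11S,12S,13S)-3,4:11,12-diepoxy-4,8,12-trimethylcyclotetradeca-1(14),7-dien-13-ol | O[C@H]1/C=C/C[C@@H]2O[C@@]2(C)CC/C=C(\C)CC[C@@H]2O[C@@]12C | intermediate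
12 | propionic anhydride | CCC(=O)OC(=O)CC | starting material
13 | propanoate ester of 11 at O13 (all stereocentres as in 11) | CCC(=O)O[C@H]1/C=C/C[C@@H]2O[C@@]2(C)CC/C=C(\C)CC[C@@H]2O[C@@]12C | intermediate
14 | (E)-tert-butyldimethylsilyl ketene acetal of 13 (methyl cis to the ring-bound oxygen) | C/C=C(O[Si](C)(C)C(C)(C)C)\O[C@H]1/C=C/C[C@@H]2O[C@@]2(C)CC/C=C(\C)CC[C@@H]2O[C@@]12C | intermediate (not isolated)
15 | tert-butyldimethylsilyl (2S)-2-[(1S,3S,4S,7E,11S,12S,13E)-3,4:11,12-diepoxy-4,8,12-trimethylcyclotetradeca-7,13-dien-1-yl]propanoate (C1 has the target's spatial arrangement; it reads S here because C14 is olefinic) | C1C[C@@H]2O[C@@]2(C)/C=C/[C@@H]([C@H](C)C(=O)O[Si](C)(C)C(C)(C)C)C[C@@H]2O[C@@]2(C)CC/C=C/1C | intermediate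
16 | tert-butyldimethylsilyl (2S)-2-[(1R,3S,4S,7E,11S,12S)-3,4:11,12-diepoxy-4,8,12-trimethylcyclotetradec-7-en-1-yl]propanoate | C1C[C@@H]2O[C@@]2(C)CC[C@@H]([C@H](C)C(=O)O[Si](C)(C)C(C)(C)C)C[C@@H]2O[C@@]2(C)CC/C=C/1C | intermediate
17 | tetrabutylammonium (2S)-2-[(1R,3S,4S,7E,11S,12S)-3,4:11,12-diepoxy-4,8,12-trimethylcyclotetradec-7-en-1-yl]propanoate | C1C[C@@H]2O[C@@]2(C)CC[C@@H]([C@H](C)C(=O)[O-])C[C@@H]2O[C@@]2(C)CC/C=C/1C.CCCC[N+](CCCC)(CCCC)CCCC | intermediate (not isolated)
18 | (1R,3R,4S,7E,11S,12S,15S)-11,12-epoxy-4-hydroxycembr-7-en-17,3-olide (δ-lactone C17(=O)–O–C3) | C1C[C@@H]2O[C@@]2(C)CC[C@@H]2C[C@@H](OC(=O)[C@H]2C)[C@@](C)(O)CC/C=C/1C | intermediate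
19 | (1R,3R,4S,7S,11S,12S,15S)-11,12-epoxy-7-hydroperoxy-4-hydroxycembr-8(19)-en-17,3-olide | C=C1CC[C@@H]2O[C@@]2(C)CC[C@@H]2C[C@@H](OC(=O)[C@H]2C)[C@@](C)(O)CC[C@@H]1OO | target

**Step count and risks**

Total steps: 12. Longest linear sequence: 12 (1 → 19); 6 and 12 are bought.

Most likely to fail, first: step 12. The ene reaction can also abstract hydrogen from C6 (giving the 8-hydroperoxide) and its facial selectivity at C7 rests on substrate control only. The fallback sets out from 18 and comes back at 19. Ene-type chlorination of 18 with NaOCl and CeCl3·7H2O in CH2Cl2/H2O puts chlorine on the less substituted olefin carbon and gives the 7-chloro-8(19)-ene lactone F6. Silver-assisted perhydrolysis of F6 (AgOSO2CF3, anhydrous H2O2 in Et2O, −20 °C) then gives 19. This fixes the regiochemistry but not C7, so the C7 epimers still need HPLC separation.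

Second: step 7. The ring closure needs a hindered aldehyde, high dilution and a ligand that overrides any bias from the neighbouring oxirane. The fallback sets out from 7 and comes back at 11. Hydrozirconation–iodination of 7 (Cp2Zr(H)Cl, then I2) gives the (E)-vinyl iodide alcohol F1, and Dess–Martin oxidation gives the iodo aldehyde F2. A Nozaki–Hiyama–Kishi macrocyclisation of F2 (CrCl2, NiCl2 cat., DMSO/THF, high dilution) gives 11 with its C13 epimer. If the ratio is poor, the mixture is oxidised (Dess–Martin) to the macrocyclic enone F3, which is reduced with the Corey–Bakshi–Shibata oxazaborolidine enantiomer (BH3·SMe2) that gives the (13S)-alcohol 11.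

Third: step 10. The C13=C14 olefin is flanked by a quaternary and a tertiary carbon, so diimide may not discriminate well against C7=C8, which is needed for step 12. The fallback sets out from 15 and comes back at 18. Buffered desilylation of 15 (Bu4NF/AcOH, THF, 0 °C) gives the unsaturated acid F4, handled as its triethylammonium salt. Carboxylate-directed hydrogenation with [Rh(nbd)(dppb)]BF4 under H2 in CH2Cl2 reduces only the γ,δ-olefin held next to the bound carboxylate and gives the saturated acid F5. Warming F5 with Cs2CO3 in DMF (50 °C) closes the lactone to 18.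

**Further compounds**

F1 | step 7 | (2S,3S,6E,10S,11S,13E)-2,3:10,11-diepoxy-14-iodo-2,6,10-trimethyltetradeca-6,13-dien-1-ol | I/C=C/C[C@@H]1O[C@@]1(C)CC/C=C(\C)CC[C@@H]1O[C@@]1(C)CO
F2 | step 7 | (2R,3S,6E,10S,11S,13E)-2,3:10,11-diepoxy-14-iodo-2,6,10-trimethyltetradeca-6,13-dienal | I/C=C/C[C@@H]1O[C@@]1(C)CC/C=C(\C)CC[C@@H]1O[C@@]1(C)C=O
F3 | step 7 | (1(14)E,7E)-3,4:11,12-diepoxy-4,8,12-trimethylcyclotetradeca-1(14),7-dien-13-one (oxiranes as in 11) | O=C1/C=C/C[C@@H]2O[C@@]2(C)CC/C=C(\C)CC[C@@H]2O[C@@]12C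
F4 | step 10 | (2S)-2-[(1S,3S,4S,7E,11S,12S,13E)-3,4:11,12-diepoxy-4,8,12-trimethylcyclotetradeca-7,13-dien-1-yl]propanoic acid | C1C[C@@H]2O[C@@]2(C)/C=C/[C@@H]([C@H](C)C(=O)O)C[C@@H]2O[C@@]2(C)CC/C=C/1C
F5 | step 10 | (2S)-2-[(1R,3S,4S,7E,11S,12S)-3,4:11,12-diepoxy-4,8,12-trimethylcyclotetradec-7-en-1-yl]propanoic acid | C1C[C@@H]2O[C@@]2(C)CC[C@@H]([C@H](C)C(=O)O)C[C@@H]2O[C@@]2(C)CC/C=C/1C
F6 | step 12 | (1R,3R,4S,11S,12S,15S)-7-chloro-11,12-epoxy-4-hydroxycembr-8(19)-en-17,3-olide (C7 epimers) | C=C1CC[C@@H]2O[C@@]2(C)CC[C@@H]2C[C@@H](OC(=O)[C@H]2C)[C@@](C)(O)CCC1Cl
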